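**Assumption:** flavan numbering (O1, C2–C4, ring A = C5–C8). The SMILES given is the (2S,4R), 2,4-trans isomer. Prenyl = 3-methylbut-2-en-1-yl; racemic compounds are written without stereodescriptors.

## Retrosynthetic overview

1. Target ⇐ bis-O-allyl (2S,4R)-flavan-4-ol ⇐ Mitsunobu inversion at C4 of the (2S,4S)-cis-alcohol.
2. cis-Alcohol ⇐ racemic 5-O-allyl-8-prenylflavanone by asymmetric transfer hydrogenation run as a kinetic resolution (fixes C2 and C4 together).
3. 8-Prenyl group ⇐ 5-O-prenyl ether by europium-catalysed Claisen–Cope shift on the intact flavanone.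
4. Flavanone ⇐ 2'-hydroxychalcone ⇐ Claisen–Schmidt aldol condensation of a ring A acetophenone (from phloroacetophenone) with a ring B aldehyde (from 4-hydroxybenzaldehyde); this is the key C–C bond.
5. Ring order: rings A and B are bought as aromatic rings; the pyran ring (ring C) is closed afterwards by oxa-Michael addition.

## Route

**Step 1**
Reactants: 1 2',4',6'-trihydroxyacetophenone
Product: 2 1-(2,6-dihydroxy-4-methoxyphenyl)ethanone
Conditions: Me2SO4 (1.0 equiv), K2CO3 (1.0 equiv), acetone, reflux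
Reagents that add atoms: dimethyl sulfate, COS(=O)(=O)OC
Why: Williamson O-methylation goes to the 4-OH, the only hydroxyl not hydrogen-bonded to the acetyl carbonyl and the most acidic one (para to C=O).

**Step 2**
Reactants: 2 1-(2,6-dihydroxy-4-methoxyphenyl)ethanone
Product: 3 1-[2-hydroxy-4-methoxy-6-(methoxymethoxy)phenyl]ethanone
Conditions: MOMCl (1.1 equiv), K2CO3, acetone, 0 °C → rt
Reagents that add atoms: chloromethyl methyl ether, COCCl
Why: O-alkylation (MOM acetal protection) stops at the mono-ether because the remaining hydroxyl is locked in a strong hydrogen bond to the carbonyl; that phenol is kept for the later ring closure.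

**Step 3**
Reactants: 4 4-hydroxybenzaldehyde
Product: 5 4-(allyloxy)benzaldehyde
Conditions: allyl bromide (1.2 equiv), K2CO3, acetone, reflux
Reagents that add atoms: allyl bromide, C=CCBr
Why: Williamson ether synthesis gives an aryl allyl ether that survives KOH, HCl/MeOH, Lewis acid, hydride transfer and Mitsunobu conditions and can be removed at the end without acid or hydrogenation.

**Step 4**
Reactants: 3 1-[2-hydroxy-4-methoxy-6-(methoxymethoxy)phenyl]ethanone; 5 4-(allyloxy)benzaldehyde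
Product: 7 (E)-3-[4-(allyloxy)phenyl]-1-[2-hydroxy-4-methoxy-6-(methoxymethoxy)phenyl]prop-2-en-1-one, via racemic aldol adduct 6 (not isolated)
Conditions: KOH (50% aq.), EtOH, 0 °C → rt, 48 h
Reagents that add atoms: none
Why: Claisen–Schmidt crossed aldol condensation: the potassium enolate of methyl ketone 3 adds to the non-enolisable aldehyde 5 and E1cB dehydration of the aldol gives the (E)-chalcone, so no stereocentre remains.

**Step 5**
Reactants: 7 (E)-3-[4-(allyloxy)phenyl]-1-[2-hydroxy-4-methoxy-6-(methoxymethoxy)phenyl]prop-2-en-1-one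
Product: 9 racemic 2-[4-(allyloxy)phenyl]-5-hydroxy-7-methoxychroman-4-one, via free dihydroxychalcone 8 (not isolated)
Conditions: 3 M HCl, MeOH, 60 °C; concentrate; then NaOAc, EtOH, reflux
Reagents that add atoms: none
Why: Acidic methanolysis cleaves the MOM acetal and the 2',6'-dihydroxychalcone closes the pyran ring by intramolecular oxa-Michael addition; the two phenols are equivalent, so there is one regioisomer, and C2 is formed racemic on purpose.

**Step 6**
Reactants: 9 racemic 2-[4-(allyloxy)phenyl]-5-hydroxy-7-methoxychroman-4-one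
Product: 10 racemic 2-[4-(allyloxy)phenyl]-7-methoxy-5-[(3-methylbut-2-en-1-yl)oxy]chroman-4-one
Conditions: 3-methylbut-2-en-1-ol (1.5 equiv), PPh3, DIAD, THF, 0 °C → rt
Reagents that add atoms: 3-methylbut-2-en-1-ol, CC(C)=CCO
Why: Mitsunobu etherification alkylates the chelated 5-OH (the only free hydroxyl) under neutral conditions, avoiding the base-induced ring opening of the flavanone that an alkyl halide/carbonate alkylation would risk.

**Step 7**
Reactants: 10 racemic 2-[4-(allyloxy)phenyl]-7-methoxy-5-[(3-methylbut-2-en-1-yl)oxy]chroman-4-one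
Product: 13 racemic 2-[4-(allyloxy)phenyl]-5-hydroxy-7-methoxy-8-(3-methylbut-2-en-1-yl)chroman-4-one, via C6 dimethylallyl dienone 11 (not isolated), via C8 prenyl dienone 12 (not isolated)
Conditions: Eu(fod)3 [europium tris(6,6,7,7,8,8,8-heptafluoro-2,2-dimethyloctane-3,5-dionate)] (10 mol%), CHCl3, 60 °C
Reagents that add atoms: none
Why: The trivalent europium Lewis acid chelates the C4 carbonyl/5-O pair and accelerates an aromatic Claisen rearrangement to C6 followed by a Cope shift to C8 (para-Claisen–Cope); the double allyl inversion gives a normal prenyl group, rearomatisation gives the chelated 5-OH, and the unchelated ring B allyl ether is inert at this temperature.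

**Step 8**
Reactants: 13 racemic 2-[4-(allyloxy)phenyl]-5-hydroxy-7-methoxy-8-(3-methylbut-2-en-1-yl)chroman-4-one
Product: 14 racemic 5-(allyloxy)-2-[4-(allyloxy)phenyl]-7-methoxy-8-(3-methylbut-2-en-1-yl)chroman-4-one
Conditions: allyl alcohol (1.5 equiv), PPh3, DIAD, THF, 0 °C → rt
Reagents that add atoms: allyl alcohol, C=CCO
Why: A second Mitsunobu etherification masks the 5-OH as a non-migrating ether, which activates the C4 ketone for reduction and prevents quinone methide formation in the later C4 inversion.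

**Step 9**
Reactants: 14 racemic 5-(allyloxy)-2-[4-(allyloxy)phenyl]-7-methoxy-8-(3-methylbut-2-en-1-yl)chroman-4-one
Product: 15 (2S,4S)-5-(allyloxy)-2-[4-(allyloxy)phenyl]-7-methoxy-8-(3-methylbut-2-en-1-yl)chroman-4-ol (2,4-cis)
Conditions: RhCl(C5Me5)[(S,S)-TsDPEN] (1 mol%; TsDPEN = N-tosyl-1,2-diphenylethane-1,2-diamine), HCO2H/Et3N (1:1), EtOAc, rt, stopped at ca. 50% conversion; chromatography
Reagents that add atoms: none
Why: Noyori–Ikariya asymmetric transfer hydrogenation run as a kinetic resolution: the (S,S)-catalyst gives the 4S carbinol (the sense known for 4-chromanone) and does so fast only for the 2S enantiomer, where this is also the substrate-preferred attack anti to the C2 aryl group, so 15 forms as the (2S,4S)-cis isomer in high ee while (2R)-14 is left behind, separated and, if wanted, racemised with base through the chalcone and recycled.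

**Step 10**
Reactants: 15 (2S,4S)-5-(allyloxy)-2-[4-(allyloxy)phenyl]-7-methoxy-8-(3-methylbut-2-en-1-yl)chroman-4-ol
Product: 16 (2S,4R)-5-(allyloxy)-2-[4-(allyloxy)phenyl]-7-methoxy-8-(3-methylbut-2-en-1-yl)chroman-4-yl 4-nitrobenzoate (2,4-trans)
Conditions: 4-nitrobenzoic acid (2 equiv), PPh3, DIAD, THF, 0 °C → rt
Reagents that add atoms: 4-nitrobenzoic acid, O=C(O)c1ccc(cc1)[N+](=O)[O-]
Why: Mitsunobu reaction: the alkoxyphosphonium ion of the secondary benzylic alcohol is displaced by 4-nitrobenzoate with inversion (4S → 4R), giving the 2,4-trans ester, which is also the isomer favoured by the peri 5-alkoxy group.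

**Step 11**
Reactants: 16 (2S,4R)-5-(allyloxy)-2-[4-(allyloxy)phenyl]-7-methoxy-8-(3-methylbut-2-en-1-yl)chroman-4-yl 4-nitrobenzoate
Product: 17 (2S,4R)-5-(allyloxy)-2-[4-(allyloxy)phenyl]-7-methoxy-8-(3-methylbut-2-en-1-yl)chroman-4-ol (2,4-trans)
Conditions: K2CO3 (0.2 equiv), MeOH/THF, rt
Reagents that add atoms: none
Why: Base-catalysed transesterification (acyl–oxygen cleavage) frees the 4R alcohol without touching the C4–O bond, and with no C4 carbonyl left the C2 centre cannot epimerise by retro-oxa-Michael opening.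

**Step 12**
Reactants: 17 (2S,4R)-5-(allyloxy)-2-[4-(allyloxy)phenyl]-7-methoxy-8-(3-methylbut-2-en-1-yl)chroman-4-ol
Product: 18 (2S,4R)-2-(4-hydroxyphenyl)-7-methoxy-8-(3-methylbut-2-en-1-yl)chroman-4,5-diol (4,5,4'-trihydroxy-7-methoxy-8-prenylflavan)
Conditions: Pd(PPh3)4 (5 mol%), morpholine (10 equiv), THF, rt, degassed; neutral work-up
Reagents that add atoms: none
Why: Tsuji–Trost deallylation: zerovalent palladium ionises both aryl allyl ethers to π-allyl complexes that morpholine traps, a non-acidic and non-reductive unmasking that leaves the C-prenyl alkene, the acid-labile benzylic 4-ol and both stereocentres untouched.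

## Compound list

1 | 2',4',6'-trihydroxyacetophenone | CC(=O)c1c(O)cc(O)cc1O | starting material
2 | 1-(2,6-dihydroxy-4-methoxyphenyl)ethanone | CC(=O)c1c(O)cc(OC)cc1O | intermediate
3 | 1-[2-hydroxy-4-methoxy-6-(methoxymethoxy)phenyl]ethanone | CC(=O)c1c(O)cc(OC)cc1OCOC | intermediate
4 | 4-hydroxybenzaldehyde | O=Cc1ccc(O)cc1 | starting material
5 | 4-(allyloxy)benzaldehyde | C=CCOc1ccc(C=O)cc1 | intermediate
6 | racemic 3-[4-(allyloxy)phenyl]-3-hydroxy-1-[2-hydroxy-4-methoxy-6-(methoxymethoxy)phenyl]propan-1-one (aldol adduct) | COCOc1cc(OC)cc(O)c1C(=O)CC(O)c1ccc(OCC=C)cc1 | intermediate (not isolated)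
7 | (E)-3-[4-(allyloxy)phenyl]-1-[2-hydroxy-4-methoxy-6-(methoxymethoxy)phenyl]prop-2-en-1-one | COCOc1cc(OC)cc(O)c1C(=O)/C=C/c1ccc(OCC=C)cc1 | intermediate
8 | (E)-3-[4-(allyloxy)phenyl]-1-(2,6-dihydroxy-4-methoxyphenyl)prop-2-en-1-one | COc1cc(O)c(C(=O)/C=C/c2ccc(OCC=C)cc2)c(O)c1 | intermediate (not isolated)
9 | racemic 2-[4-(allyloxy)phenyl]-5-hydroxy-7-methoxychroman-4-one | COc1cc(O)c2C(=O)CC(c3ccc(OCC=C)cc3)Oc2c1 | intermediate
10 | racemic 2-[4-(allyloxy)phenyl]-7-methoxy-5-[(3-methylbut-2-en-1-yl)oxy]chroman-4-one | COc1cc(OCC=C(C)C)c2C(=O)CC(c3ccc(OCC=C)cc3)Oc2c1 | intermediate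
11 | 2-[4-(allyloxy)phenyl]-7-methoxy-6-(2-methylbut-3-en-2-yl)-2,3-dihydro-4H-chromene-4,5(6H)-dione (mixture of stereoisomers) | COC1=CC2=C(C(=O)CC(c3ccc(OCC=C)cc3)O2)C(=O)C1C(C)(C)C=C | intermediate (not isolated)
12 | 2-[4-(allyloxy)phenyl]-7-methoxy-8-(3-methylbut-2-en-1-yl)-2,3-dihydro-4H-chromene-4,5(8H)-dione (mixture of stereoisomers) | COC1=CC(=O)C2=C(OC(c3ccc(OCC=C)cc3)CC2=O)C1CC=C(C)C | intermediate (not isolated)
13 | racemic 2-[4-(allyloxy)phenyl]-5-hydroxy-7-methoxy-8-(3-methylbut-2-en-1-yl)chroman-4-one | COc1cc(O)c2C(=O)CC(c3ccc(OCC=C)cc3)Oc2c1CC=C(C)C | intermediate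
14 | racemic 5-(allyloxy)-2-[4-(allyloxy)phenyl]-7-methoxy-8-(3-methylbut-2-en-1-yl)chroman-4-one | COc1cc(OCC=C)c2C(=O)CC(c3ccc(OCC=C)cc3)Oc2c1CC=C(C)C | intermediate
15 | (2S,4S)-5-(allyloxy)-2-[4-(allyloxy)phenyl]-7-methoxy-8-(3-methylbut-2-en-1-yl)chroman-4-ol | COc1cc(OCC=C)c2c(c1CC=C(C)C)O[C@H](c1ccc(OCC=C)cc1)C[C@@H]2O | intermediate
16 | (2S,4R)-5-(allyloxy)-2-[4-(allyloxy)phenyl]-7-methoxy-8-(3-methylbut-2-en-1-yl)chroman-4-yl 4-nitrobenzoate | COc1cc(OCC=C)c2c(c1CC=C(C)C)O[C@H](c1ccc(OCC=C)cc1)C[C@H]2OC(=O)c1ccc(cc1)[N+](=O)[O-] | intermediate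
17 | (2S,4R)-5-(allyloxy)-2-[4-(allyloxy)phenyl]-7-methoxy-8-(3-methylbut-2-en-1-yl)chroman-4-ol | COc1cc(OCC=C)c2c(c1CC=C(C)C)O[C@H](c1ccc(OCC=C)cc1)C[C@H]2O | intermediate
18 | (2S,4R)-2-(4-hydroxyphenyl)-7-methoxy-8-(3-methylbut-2-en-1-yl)chroman-4,5-diol | COc1cc(O)c2c(c1CC=C(C)C)O[C@H](c1ccc(O)cc1)C[C@H]2O | target

## Summary

Total step count: 12.
Longest linear sequence: 11 steps (steps 1, 2, 4–12 from compound 1; step 3 is the one-step side branch).

### Steps most likely to fail

**Step 7 (Claisen–Cope shift).** The C6 dienone can tautomerise before the Cope shift, giving the 6-(1,1-dimethylallyl) isomer instead of the 8-prenyl compound. The fallback sets out from 2 and comes back at 13, putting the prenyl group on ring A before the aldol step: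
- C-prenylation of 2 with prenyl bromide in cold aqueous KOH gives 1-[2,6-dihydroxy-4-methoxy-3-(3-methylbut-2-en-1-yl)phenyl]ethanone F1.
- MOMCl/K2CO3 protects the less hindered hydroxyl (the one not flanked by the prenyl group) to give 1-[2-hydroxy-4-methoxy-6-(methoxymethoxy)-3-(3-methylbut-2-en-1-yl)phenyl]ethanone F2.
- Claisen–Schmidt condensation with 5 (KOH, EtOH) gives the prenylated chalcone (E)-3-[4-(allyloxy)phenyl]-1-[2-hydroxy-4-methoxy-6-(methoxymethoxy)-3-(3-methylbut-2-en-1-yl)phenyl]prop-2-en-1-one F3.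
- NaOAc in refluxing EtOH closes the pyran ring through the only free phenol, which fixes the prenyl group at C8, giving racemic 2-[4-(allyloxy)phenyl]-7-methoxy-5-(methoxymethoxy)-8-(3-methylbut-2-en-1-yl)chroman-4-one F4.
- Mild acidic methanolysis (dilute HCl, MeOH, 40 °C) removes the MOM group and gives 13; the prenyl group then has no free ortho-hydroxyl, so it cannot cyclise to a chroman.

**Step 9 (kinetic resolution).** The selectivity factor with a peri 5-allyloxy group and an 8-prenyl group is not assured, and the yield is capped at 50% per pass. The fallback sets out from 14 and comes back at 17, replacing catalytic resolution by separation of diastereomers: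
- NaBH4 (MeOH/THF, 0 °C) reduces 14 to the racemic 2,4-cis alcohol, rac-(2S*,4S*)-5-(allyloxy)-2-[4-(allyloxy)phenyl]-7-methoxy-8-(3-methylbut-2-en-1-yl)chroman-4-ol F5.
- Mitsunobu inversion with (S)-2-methoxy-2-phenylacetic acid (PPh3, DIAD) gives two diastereomeric 2,4-trans esters, separated by chromatography or crystallisation: the wanted (2S,4R)-chroman-4-yl (S)-2-methoxy-2-phenylacetate F6 and the unwanted (2R,4S)-chroman-4-yl (S)-2-methoxy-2-phenylacetate F7.
- K2CO3/MeOH methanolysis of F6 gives 17.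

**Step 10 (Mitsunobu inversion).** The C4 position is a very electron-rich, peri-hindered benzylic centre, so ionisation, elimination to the flav-3-ene or incomplete inversion may compete. The fallback sets out from 15 and comes back at 17, using ionisation on purpose:
- Stirring 15 dilute in acetic acid (rt to 40 °C) lets the C4 cation equilibrate. It is captured mainly as the 2,4-trans acetate, (2S,4R)-5-(allyloxy)-2-[4-(allyloxy)phenyl]-7-methoxy-8-(3-methylbut-2-en-1-yl)chroman-4-yl acetate F8, because the pseudo-axial 4-substituent avoids the peri 5-allyloxy group while the 2-aryl group stays equatorial.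
- K2CO3/MeOH then gives 17; any cis alcohol is separated and resubmitted.

## Further compounds

F1 | step 7 | 1-[2,6-dihydroxy-4-methoxy-3-(3-methylbut-2-en-1-yl)phenyl]ethanone | CC(=O)c1c(O)c(CC=C(C)C)c(OC)cc1O
F2 | step 7 | 1-[2-hydroxy-4-methoxy-6-(methoxymethoxy)-3-(3-methylbut-2-en-1-yl)phenyl]ethanone | CC(=O)c1c(O)c(CC=C(C)C)c(OC)cc1OCOC
F3 | step 7 | (E)-3-[4-(allyloxy)phenyl]-1-[2-hydroxy-4-methoxy-6-(methoxymethoxy)-3-(3-methylbut-2-en-1-yl)phenyl]prop-2-en-1-one | COCOc1cc(OC)c(CC=C(C)C)c(O)c1C(=O)/C=C/c1ccc(OCC=C)cc1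
F4 | step 7 | racemic 2-[4-(allyloxy)phenyl]-7-methoxy-5-(methoxymethoxy)-8-(3-methylbut-2-en-1-yl)chroman-4-one | COCOc1cc(OC)c(CC=C(C)C)c2OC(c3ccc(OCC=C)cc3)CC(=O)c12
F5 | step 9 | racemic 2,4-cis-5-(allyloxy)-2-[4-(allyloxy)phenyl]-7-methoxy-8-(3-methylbut-2-en-1-yl)chroman-4-ol (1:1 mixture of 2S,4S and 2R,4R) | COc1cc(OCC=C)c2c(c1CC=C(C)C)O[C@H](c1ccc(OCC=C)cc1)C[C@@H]2O.COc1cc(OCC=C)c2c(c1CC=C(C)C)O[C@@H](c1ccc(OCC=C)cc1)C[C@H]2O
F6 | step 9 | (2S,4R)-5-(allyloxy)-2-[4-(allyloxy)phenyl]-7-methoxy-8-(3-methylbut-2-en-1-yl)chroman-4-yl (S)-2-methoxy-2-phenylacetate | COc1cc(OCC=C)c2c(c1CC=C(C)C)O[C@H](c1ccc(OCC=C)cc1)C[C@H]2OC(=O)[C@@H](OC)c1ccccc1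
F7 | step 9 | (2R,4S)-5-(allyloxy)-2-[4-(allyloxy)phenyl]-7-methoxy-8-(3-methylbut-2-en-1-yl)chroman-4-yl (S)-2-methoxy-2-phenylacetate | COc1cc(OCC=C)c2c(c1CC=C(C)C)O[C@@H](c1ccc(OCC=C)cc1)C[C@@H]2OC(=O)[C@@H](OC)c1ccccc1
F8 | step 10 | (2S,4R)-5-(allyloxy)-2-[4-(allyloxy)phenyl]-7-methoxy-8-(3-methylbut-2-en-1-yl)chroman-4-yl acetate | COc1cc(OCC=C)c2c(c1CC=C(C)C)O[C@H](c1ccc(OCC=C)cc1)C[C@H]2OC(C)=O
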